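## Structural features

Diaporindene G (35) is an indane. Benzene ring A (C3a–C7a) is fused to five-membered ring B, in which C1 is a diarylmethine, C2 carries an exocyclic isopropylidene group and C3 is a methylene; ring A bears a phenol at C6 and a formyl group at C7, next to the ring-fusion carbon C7a. C1 is bonded through C8' to a 6'-methyl-2',3'-dihydro-1,4-benzodioxine (rings C and D) whose C2' carries a 2-hydroxypropan-2-yl group and whose O1' lies ortho to the C1–C8' bond. The two stereocentres, C1 (R) and C2' (S), are not adjacent: C8', C8a' and O1' lie between them, so neither can direct the other and each needs its own external control. The fragile points are: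
- the C1–H bond, which is doubly benzylic and allylic, so that acid, strong base or metal hydrides can pull the tetrasubstituted alkene into ring B as an indene and erase C1;
- the free salicylaldehyde and the acid-sensitive tertiary alcohol;
- in intermediates, the benzylic C3 position para to the C6 oxygen, which expels a leaving group as a quinone methide once that oxygen is unmasked.

The real difficulty is the congestion at C1, flanked by two ortho-substituted aryl rings and a tetrasubstituted alkene, and the need to build C2=C(CH3)2 beside it without disturbing C1–H. The key step uses the two identical methyl groups on the exocyclic carbon of C2: a prop-1-ynyl group on C1 already contains C2, the exocyclic carbon and one methyl, so a ring bond from C3 to the inner alkyne carbon and a new methyl on the outer alkyne carbon complete ring B, and the geometry of addition is irrelevant. Configuration check: the acyclic precursor 31 and the cyclised product 33 have the same spatial arrangement at C1 (R in both, since the key step does not touch this carbon) and S at C2'.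

## Logic of the disconnections

35 ⇒ 34 ⇒ 33. No skeletal bond is cut. The C7 formyl group is traced back to CH2OH and the C6 phenol and that CH2OH to two triisopropylsilyl ethers, because a free salicylaldehyde would not survive the organometallic steps. The gain is a robust, non-acidic end game. The demand is an oxidant that takes only the benzylic alcohol and a buffered fluoride step that spares C1–H.

33 ⇒ 31 + 32. The ring bond C2–C3 and the bond from the exocyclic carbon to one methyl are cut. Both flank the tetrasubstituted alkene, and making that alkene from an alkyne avoids any olefination next to the epimerisable C1. Ring B and the alkene disappear, leaving an open propargylic diarylmethine with a benzylic chloride. The forward step must let the benzylpalladium add to the alkyne before it is methylated, and must leave C1–H alone.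

31 ⇒ 30 ⇒ 29. The C3–Cl bond is traced to C3–OH, and that alcohol and the tertiary alcohol to an oxanyl acetal and a trimethylsilyl ether. The chloride cannot pass through the nickel coupling, and C3 must be oxygenated from the start: chlorinating an aryl methyl group late would not distinguish it from the second aryl methyl, the C1–H and the CH2O group. The demand is a pair of acid-labile groups that leave together while the TIPS ethers stay, and a chlorination that takes a benzylic but not a tertiary alcohol.

29 ⇒ 13 + 26 (through 28). The C1–C8' bond is cut. This splits the molecule into two halves of similar size and lets C1 be set by a catalyst from a racemic electrophile. The more crowded aryl group is placed on the radical-forming partner and the mono-ortho-substituted one on zinc. The demand is an enantioconvergent nickel arylation at a propargylic carbon bearing a 2,6-disubstituted aryl group, with coupling at the propargylic and not the allenyl terminus.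

13 ⇒ 10 + 11, and 10 ⇒ 8. The C1–alkyne bond and then the C7a–C1 bond are cut (alkynyl Grignard addition; formylation of an aryllithium). The gain is a simple tetrasubstituted aryl bromide. The demand is that the ortho-lithiated benzyl silyl ether does not undergo silyl migration, which is why TIPS is used.

8 ⇒ 7 ⇒ 6 ⇒ 4 ⇒ 2 ⇒ 1. The C7–formyl carbon bond is cut and the C6–O bond is traced to C6–F. The position between bromine and fluorine is by far the most acidic, which gives complete regiocontrol over the contiguous 1,2,3,4-pattern, and fluorine then serves as the leaving group for oxygen. The demand is low temperature (no aryne) and a substitution that spares bromine.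

26 ⇒ 25 ⇒ 22 ⇒ 21 + 16. The O1'–C2' bond (ring closure, with inversion) and the O4'–C3' bond are cut, and C8a'–O1' is traced to C8a'–CHO (Baeyer–Villiger). O1' must attack a secondary carbon, which is only realistic intramolecularly; so O4' is alkylated first while O1' is still masked as a formyl group, and no catechol regiochemistry problem arises. The demand is direct displacement of the sulfonate (not epoxide opening) and a 6-exo closure under base.

21 ⇒ 19 ⇒ 17, and 16 ⇒ 14. The same halogen-flanked lithiation/formylation and fluoride displacement are used for the second ring; the epoxide comes from an asymmetric epoxidation of the allylic alcohol, which fixes the configuration that is inverted to give C2'.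

## Other disconnections considered

Alternative 1: The cut runs through ring A (C3a–C7a, C4–C5 and C6–C7), unravelling it into three alkynes held by C1–C2–C3 and by a diisopropylsilyl ether between the C7 CH2O oxygen and C6: triyne A1. Forward, RhCl(PPh3)3 would trimerise A1 to benzoxasilole A2, closing ring B, ring A and a temporary five-membered siloxane at once. Tamao–Fleming oxidation of the aryl–silicon bond would then give the C6 phenol and free the C7 CH2OH, and a benzylic oxidation would finish.
- In favour: three C–C bonds and three rings in one step, with full regiocontrol over the 1,2,3,4-substituted benzene because every alkyne is tethered. On bonds formed per step this is better than the chosen plan (two bonds, one ring), and the end game is of equal length.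
- Against: A1 still needs C1 set beforehand, now at a carbon that is benzylic, propargylic and allylic at once, which a rhodium hydride or trace base could isomerise. The tetrasubstituted alkene sits in the diyne tether and can compete for the metallacycle. The peroxide/fluoride oxidation of a hindered diisopropylarylsilane would have to be run on a product with an epimerisable C1.
- Comparison: both plans close ring B in a five-membered metal-mediated step and neither sets a stereocentre there (equal). The chosen plan asks less of its substrate (one alkyne, one C–Cl bond). A1 needs two separately built alkyne arms on a chiral core, so the route is estimated to be two or three steps longer.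

Alternative 2: The cut is C1–C2 with C1 as the electrophile. The precursor is benzhydrol A3: its second aryl ring has a free phenol ortho to the carbinol (dioxane not yet closed, O4' as an allyl ether) and ring A carries a CH2–C(SiMe3)=C(CH3)2 chain. Forward, a BINOL-derived phosphoric acid would dehydrate A3 to an ortho-quinone methide, the silicon-bearing alkene carbon would add to C1, and loss of silicon from the β-silyl cation would leave C2=C(CH3)2 in A4.
- In favour: ring B, the tetrasubstituted alkene and C1 arise in one catalytic step. On stereochemical economy this is better than the chosen plan, whose key step sets no stereocentre. Ipso-substitution fixes the alkene position as cleanly as methyl capture does (equal).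
- Against: the acid must ionise a benzhydrol next to a 2,6-disubstituted aryl group and then discriminate the faces of a twisted, hindered quinone methide. Protodesilylation and proton loss from the tertiary cation toward the ring are acid-promoted side paths. Because O1' is used as the activating phenol, the dioxane ring and C2' must be added to A4 afterwards (deallylation, selective alkylation of O4', closure by the hindered O1').
- Comparison: the same ring B bond set is made with reversed polarity. The cationic mechanism exposes alkene and C1–H to acid, whereas the palladium step runs under weak base. Length is about equal before the key step and an estimated three or four steps longer after it.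

Alternative 3: The cut is C1–C7a. The precursor is aryl bromide A5, with bromine on C7a and a methyl carbonate on C1 of an allylic and benzylic carbinol, racemic at C1. Forward, NiBr2(dme), a chiral bis(oxazoline) and manganese powder would join the two electrophilic carbons, closing ring B and setting C1 by enantioconvergent capture, to give A6.
- In favour: ring closure and C1 control coincide, the alkene is already in place, and no arylzinc has to be made. C3 never carries a leaving group, so the quinone-methide hazard of the chosen precursor is absent. On these points it is better; on length it is about equal.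
- Against: the allyl fragment can bond to the aryl carbon at C1 or at the C(CH3)2 terminus (both five-membered), so regio- and enantioselectivity must be solved together. Oxidative addition must occur at a bromide with two ortho substituents. Asymmetric reductive aryl–allyl couplings are established for intermolecular, unhindered cases and not for this ring closure. Making A5 needs selective metalation of a vinyl halide beside the aryl bromide.
- Comparison: the chosen plan separates the two problems, setting C1 by a known class of nickel arylation and closing ring B by a step that cannot affect C1. Alternative 3 fuses them in one step of lower precedent.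

Key step: step 17

Remark on the chemistry: the core is numbered as an indane (C1 diarylmethine, C2 alkylidene carbon, C3 CH2, C6 phenol carbon, C7 formyl-bearing carbon) and the benzodioxane with primed locants; the oxan-2-yl acetal carbon is carried as a mixture of epimers and is left undefined in names and SMILES.
Assumption: compounds 1, 11 (as a THF solution), 14, 17 and 32 are purchased.

## Route

Step 1
Reactants: 1 (2-bromo-4-fluorophenyl)methanol
Product: 2 2-[(2-bromo-4-fluorophenyl)methoxy]oxane
Conditions: 3,4-dihydro-2H-pyran, PPTS (cat.), CH2Cl2, rt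
Reagents that add atoms: 3,4-dihydro-2H-pyran, C1=COCCC1
Why: Acid-catalysed addition of the alcohol to the enol ether (tetrahydropyranylation); the acetal is inert to the amide base, hydride, alkyllithium and Grignard reagents used later and is removed by mild acid that leaves TIPS ethers alone.

Step 2
Reactants: 2 2-[(2-bromo-4-fluorophenyl)methoxy]oxane
Product: 4 2-bromo-6-fluoro-3-(oxan-2-yloxymethyl)benzaldehyde, via aryllithium 3 (not isolated)
Conditions: LiN(iPr)2, THF, −78 °C; then DMF, −78 °C; aq NH4Cl
Reagents that add atoms: N,N-dimethylformamide, CN(C)C=O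
Why: Directed ortho-lithiation: the C–H flanked by bromine and fluorine is by far the most acidic and a lithium amide does not exchange with the aryl bromide; formylation of the aryllithium at −78 °C (below the onset of aryne formation) places the future C7 carbon between the halogens.

Step 3
Reactants: 4 2-bromo-6-fluoro-3-(oxan-2-yloxymethyl)benzaldehyde
Product: 6 2-bromo-6-hydroxy-3-(oxan-2-yloxymethyl)benzaldehyde, via sulfonylethyl aryl ether 5 (not isolated)
Conditions: HOCH2CH2SO2Me, NaH, DMF, 0 °C → rt; pH 6 buffer
Reagents that add atoms: 2-(methylsulfonyl)ethanol, CS(=O)(=O)CCO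
Why: Nucleophilic aromatic substitution: the alkoxide displaces fluoride ortho to the formyl group (fluoride is a far better nucleofuge than bromide here), and excess base eliminates methyl vinyl sulfone (E1cB) to leave the phenoxide; this hydroxide surrogate avoids Cannizzaro conditions.

Step 4
Reactants: 6 2-bromo-6-hydroxy-3-(oxan-2-yloxymethyl)benzaldehyde
Product: 7 3-bromo-2-(hydroxymethyl)-4-(oxan-2-yloxymethyl)phenol
Conditions: NaBH4, MeOH–THF, 0 °C
Reagents that add atoms: none
Why: Borohydride reduction of the aldehyde; a neutral work-up avoids loss of the acetal and quinone methide formation from the salicyl alcohol.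

Step 5
Reactants: 7 3-bromo-2-(hydroxymethyl)-4-(oxan-2-yloxymethyl)phenol
Product: 8 {2-bromo-3-(oxan-2-yloxymethyl)-6-[tri(propan-2-yl)silyloxy]phenyl}methoxy-tri(propan-2-yl)silane
Conditions: iPr3SiCl, imidazole, DMAP (cat.), DMF, rt → 40 °C
Reagents that add atoms: chlorotri(propan-2-yl)silane, CC(C)[Si](Cl)(C(C)C)C(C)C
Why: Silylation of the phenol and the primary alcohol; TIPS is chosen over TBS because the aryl ether must survive carbonate at 85 °C in step 17 (its loss beside the para CH2Cl would release a quinone methide), must not migrate to the ortho aryllithium in step 6 and must outlast the acid of step 15.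

Step 6
Reactants: 8 {2-bromo-3-(oxan-2-yloxymethyl)-6-[tri(propan-2-yl)silyloxy]phenyl}methoxy-tri(propan-2-yl)silane
Product: 10 6-(oxan-2-yloxymethyl)-3-[tri(propan-2-yl)silyloxy]-2-[tri(propan-2-yl)silyloxymethyl]benzaldehyde, via aryllithium 9 (not isolated)
Conditions: n-BuLi, THF, −78 °C; then DMF, −78 → 0 °C; aq NH4Cl
Reagents that add atoms: N,N-dimethylformamide, CN(C)C=O
Why: Bromine–lithium exchange followed by formylation; the bulk of TIPS suppresses the retro-Brook (oxygen-to-carbon silyl) shift open to an ortho-lithiated benzyl silyl ether.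

Step 7
Reactants: 10 6-(oxan-2-yloxymethyl)-3-[tri(propan-2-yl)silyloxy]-2-[tri(propan-2-yl)silyloxymethyl]benzaldehyde; 11 prop-1-yn-1-ylmagnesium bromide
Product: 13 methyl 1-{6-(oxan-2-yloxymethyl)-3-[tri(propan-2-yl)silyloxy]-2-[tri(propan-2-yl)silyloxymethyl]phenyl}but-2-yn-1-yl carbonate (racemic at the carbinol carbon), via bromomagnesium alkoxide 12 (not isolated)
Conditions: CH3C≡CMgBr, THF, 0 °C; then ClCO2Me, DMAP (cat.), 0 °C → rt
Reagents that add atoms: methyl chloroformate, COC(=O)Cl
Why: 1,2-Addition of the slim alkynyl Grignard reagent to the hindered aldehyde, then acylation of the alkoxide in the same flask; the carbinol centre is deliberately racemic because step 14 is enantioconvergent.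

Step 8
Reactants: 14 3-methylbut-2-en-1-ol (prenol)
Product: 16 [(2R)-3,3-dimethyloxiran-2-yl]methyl 3-nitrobenzenesulfonate, via epoxy alcohol 15 (not isolated)
Conditions: Ti(OiPr)4 (cat.), D-(−)-diisopropyl tartrate (cat.), t-BuOOH, 4 Å MS, CH2Cl2, −20 °C; P(OMe)3; then 3-O2NC6H4SO2Cl, Et3N, DMAP (cat.), −10 °C
Reagents that add atoms: tert-butyl hydroperoxide, CC(C)(C)OO; 3-nitrobenzenesulfonyl chloride, O=S(=O)(Cl)c1cccc(c1)[N+](=O)[O-]
Why: Sharpless asymmetric epoxidation; natural L-(+)-tartrate gives the 2S series from primary allylic alcohols, so the D-(−) ester should deliver the 2R epoxy alcohol. Sulfonylation in the same flask avoids isolating the volatile, water-soluble epoxy alcohol and gives a crystalline ester whose enantiopurity should be upgradable by recrystallisation.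

Step 9
Reactants: 17 1-bromo-3-fluoro-5-methylbenzene
Product: 19 2-bromo-6-fluoro-4-methylbenzaldehyde, via aryllithium 18 (not isolated)
Conditions: LiN(iPr)2, THF, −78 °C; then DMF, −78 °C; aq NH4Cl
Reagents that add atoms: N,N-dimethylformamide, CN(C)C=O
Why: Directed ortho-lithiation at the position between bromine and fluorine and formylation, as in step 2; the formyl carbon marks the carbon that will become C8a' bearing O1'.

Step 10
Reactants: 19 2-bromo-6-fluoro-4-methylbenzaldehyde
Product: 21 2-bromo-6-hydroxy-4-methylbenzaldehyde, via sulfonylethyl aryl ether 20 (not isolated)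
Conditions: HOCH2CH2SO2Me, NaH, DMF, 0 °C → rt; dilute HCl
Reagents that add atoms: 2-(methylsulfonyl)ethanol, CS(=O)(=O)CCO
Why: Nucleophilic aromatic substitution of the formyl-activated fluoride and E1cB release of the phenoxide, as in step 3; the oxygen introduced is O4'.

Step 11
Reactants: 21 2-bromo-6-hydroxy-4-methylbenzaldehyde; 16 [(2R)-3,3-dimethyloxiran-2-yl]methyl 3-nitrobenzenesulfonate
Product: 22 2-bromo-6-{[(2R)-3,3-dimethyloxiran-2-yl]methoxy}-4-methylbenzaldehyde
Conditions: K2CO3, DMF, 40 °C
Reagents that add atoms: none
Why: Williamson ether synthesis: the phenoxide displaces the primary sulfonate directly, since attack on the epoxide would have to occur at a quaternary or a neopentyl-like carbon; the epoxide centre therefore keeps its R configuration.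

Step 12
Reactants: 22 2-bromo-6-{[(2R)-3,3-dimethyloxiran-2-yl]methoxy}-4-methylbenzaldehyde
Product: 25 2-[(2S)-8-bromo-6-methyl-2,3-dihydro-1,4-benzodioxin-2-yl]propan-2-ol, via aryl formate 23 (not isolated), via epoxy phenoxide 24 (not isolated)
Conditions: mCPBA, NaHCO3, CH2Cl2, 0 °C → rt; then K2CO3, MeOH, rt → 45 °C
Reagents that add atoms: 3-chloroperoxybenzoic acid, OOC(=O)c1cccc(Cl)c1
Why: Baeyer–Villiger oxidation: the alkoxy-substituted aryl group migrates in the Criegee intermediate to give the aryl formate. Methanolysis frees the phenoxide next to bromine, which opens the epoxide at its secondary carbon in a 6-exo-tet SN2 reaction (the 7-endo path would be substitution at a tertiary carbon). Inversion converts the R epoxide carbon into S-configured C2'.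

Step 13
Reactants: 25 2-[(2S)-8-bromo-6-methyl-2,3-dihydro-1,4-benzodioxin-2-yl]propan-2-ol
Product: 26 {2-[(2S)-8-bromo-6-methyl-2,3-dihydro-1,4-benzodioxin-2-yl]propan-2-yl}oxy-trimethylsilane
Conditions: Me3SiCl, imidazole, DMF, rt
Reagents that add atoms: chlorotrimethylsilane, C[Si](C)(C)Cl
Why: Silylation of the tertiary alcohol so that no alkoxide accompanies the arylzinc reagent in step 14; the group leaves together with the acetal in step 15.

Step 14
Reactants: 13 methyl 1-{6-(oxan-2-yloxymethyl)-3-[tri(propan-2-yl)silyloxy]-2-[tri(propan-2-yl)silyloxymethyl]phenyl}but-2-yn-1-yl carbonate; 26 {2-[(2S)-8-bromo-6-methyl-2,3-dihydro-1,4-benzodioxin-2-yl]propan-2-yl}oxy-trimethylsilane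
Product: 29 (2S)-6-methyl-8-[(1R)-1-{6-(oxan-2-yloxymethyl)-3-[tri(propan-2-yl)silyloxy]-2-[tri(propan-2-yl)silyloxymethyl]phenyl}but-2-yn-1-yl]-2-[2-(trimethylsilyloxy)propan-2-yl]-2,3-dihydro-1,4-benzodioxine, via aryllithium 27 (not isolated), via arylzinc iodide 28 (not isolated)
Conditions: 26, n-BuLi, THF, −78 °C; ZnI2, −78 → 0 °C; then 13, NiCl2(dme) (10 mol %), 2,6-bis[(3aS,8aR)-3a,8a-dihydro-8H-indeno[1,2-d]oxazol-2-yl]pyridine or its antipode (13 mol %), DME–THF, −20 → 0 °C
Reagents that add atoms: none
Why: Nickel/pybox-catalysed enantioconvergent Negishi arylation of a racemic propargylic carbonate: both enantiomers of 13 give a common propargylic radical that is captured by an aryl–nickel pybox complex, so C1 is set by the ligand. The ligand antipode that gives 1R is chosen on a test scale, and because C2' is already fixed any minor C1 epimer is a diastereomer that can be removed. The crowded aryl group is placed on the radical partner and the mono-ortho-substituted one on zinc.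

Step 15
Reactants: 29 (2S)-6-methyl-8-[(1R)-1-{6-(oxan-2-yloxymethyl)-3-[tri(propan-2-yl)silyloxy]-2-[tri(propan-2-yl)silyloxymethyl]phenyl}but-2-yn-1-yl]-2-[2-(trimethylsilyloxy)propan-2-yl]-2,3-dihydro-1,4-benzodioxine
Product: 30 2-[(2S)-8-{(1R)-1-[6-(hydroxymethyl)-3-[tri(propan-2-yl)silyloxy]-2-[tri(propan-2-yl)silyloxymethyl]phenyl]but-2-yn-1-yl}-6-methyl-2,3-dihydro-1,4-benzodioxin-2-yl]propan-2-ol
Conditions: PPTS, MeOH, 40 °C
Reagents that add atoms: none
Why: Acid-catalysed acetal exchange and methanolysis of the tertiary trimethylsilyl ether; both groups are far more acid-labile than the primary and aryl TIPS ethers, and the buffered weak acid does not ionise the benzylic alcohol.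

Step 16
Reactants: 30 2-[(2S)-8-{(1R)-1-[6-(hydroxymethyl)-3-[tri(propan-2-yl)silyloxy]-2-[tri(propan-2-yl)silyloxymethyl]phenyl]but-2-yn-1-yl}-6-methyl-2,3-dihydro-1,4-benzodioxin-2-yl]propan-2-ol
Product: 31 2-[(2S)-8-{(1R)-1-[6-(chloromethyl)-3-[tri(propan-2-yl)silyloxy]-2-[tri(propan-2-yl)silyloxymethyl]phenyl]but-2-yn-1-yl}-6-methyl-2,3-dihydro-1,4-benzodioxin-2-yl]propan-2-ol
Conditions: N-chlorosuccinimide, Me2S, CH2Cl2, −20 → 0 °C; filtration through a short pad, used at once
Reagents that add atoms: N-chlorosuccinimide, O=C1CCC(=O)N1Cl
Why: Corey–Kim chlorination: the chlorosulfonium salt activates the alcohol and chloride displaces dimethyl sulfoxide at the primary benzylic carbon; the tertiary alcohol cannot be displaced and is returned on work-up. The product is not chromatographed because a benzylic chloride para to a silyloxy group ionises easily.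

Step 17
Reactants: 31 2-[(2S)-8-{(1R)-1-[6-(chloromethyl)-3-[tri(propan-2-yl)silyloxy]-2-[tri(propan-2-yl)silyloxymethyl]phenyl]but-2-yn-1-yl}-6-methyl-2,3-dihydro-1,4-benzodioxin-2-yl]propan-2-ol; 32 trimethylboroxine
Product: 33 2-[(2S)-6-methyl-8-{(1R)-2-(propan-2-ylidene)-6-[tri(propan-2-yl)silyloxy]-7-[tri(propan-2-yl)silyloxymethyl]-2,3-dihydro-1H-inden-1-yl}-2,3-dihydro-1,4-benzodioxin-2-yl]propan-2-ol
Conditions: Pd(PPh3)4 (10 mol %), K2CO3, 1,4-dioxane (degassed, dry), 85 °C
Reagents that add atoms: none
Why: Proposed new method: zerovalent palladium inserts into the benzylic C3–Cl bond to give a benzylpalladium chloride that has no β-hydrogen; it adds syn across the tethered alkyne, forming C3–C2 and placing palladium on the outer alkyne carbon. The closest known reaction types are alkyne insertions of benzylpalladium halides and cyclisation–Suzuki–Miyaura cascades started from aryl or alkenyl halides. Ring B closes in the 5-exo-dig mode, the only one open to a syn insertion, since a 6-endo closure would require anti addition. The alkenylpalladium then transmetalates with the carbonate-activated methylboron reagent and reductive elimination forms the second C–CH3 bond. No stereocentre is created: C1 is preset as R, is not part of any bond change, and K2CO3 in dioxane is too weak a base to remove C1–H from substrate or product. The selectivity needed is insertion ahead of direct methylation of the benzylpalladium; the intramolecular five-membered closure should outrun the slow bimolecular transfer of methyl from boron. Because both exocyclic substituents end as methyl, the geometry of the insertion does not matter. The aryl TIPS ether is expected to hold under these conditions, which keeps the para benzylic chloride from collapsing to a quinone methide.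

Step 18
Reactants: 33 2-[(2S)-6-methyl-8-{(1R)-2-(propan-2-ylidene)-6-[tri(propan-2-yl)silyloxy]-7-[tri(propan-2-yl)silyloxymethyl]-2,3-dihydro-1H-inden-1-yl}-2,3-dihydro-1,4-benzodioxin-2-yl]propan-2-ol
Product: 34 (1R)-7-(hydroxymethyl)-1-[(2S)-2-(2-hydroxypropan-2-yl)-6-methyl-2,3-dihydro-1,4-benzodioxin-8-yl]-2-(propan-2-ylidene)-2,3-dihydro-1H-inden-6-ol
Conditions: Bu4NF, AcOH, THF, 0 °C → rt
Reagents that add atoms: none
Why: Fluoride cleaves both Si–O bonds; acetic acid buffers the phenoxide so that the doubly benzylic, allylic C1–H and the exocyclic alkene are not disturbed.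

Step 19
Reactants: 34 (1R)-7-(hydroxymethyl)-1-[(2S)-2-(2-hydroxypropan-2-yl)-6-methyl-2,3-dihydro-1,4-benzodioxin-8-yl]-2-(propan-2-ylidene)-2,3-dihydro-1H-inden-6-ol
Product: 35 diaporindene G, (1R)-6-hydroxy-1-[(2S)-2-(2-hydroxypropan-2-yl)-6-methyl-2,3-dihydro-1,4-benzodioxin-8-yl]-2-(propan-2-ylidene)-2,3-dihydro-1H-indene-7-carbaldehyde
Conditions: MnO2 (activated), CH2Cl2, rt
Reagents that add atoms: none
Why: MnO2 oxidises benzylic alcohols selectively; the tertiary alcohol is inert, and a salicyl alcohol should give the hydrogen-bonded salicylaldehyde without acid or base that could move the alkene.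

## Compound list

1 | (2-bromo-4-fluorophenyl)methanol | OCc1ccc(F)cc1Br | starting material
2 | 2-[(2-bromo-4-fluorophenyl)methoxy]oxane (epimers at the acetal carbon) | Fc1ccc(COC2CCCCO2)c(Br)c1 | intermediate
3 | [2-bromo-6-fluoro-3-(oxan-2-yloxymethyl)phenyl]lithium | [Li]c1c(F)ccc(COC2CCCCO2)c1Br | intermediate (not isolated)
4 | 2-bromo-6-fluoro-3-(oxan-2-yloxymethyl)benzaldehyde | O=Cc1c(F)ccc(COC2CCCCO2)c1Br | intermediate
5 | 2-bromo-6-[2-(methylsulfonyl)ethoxy]-3-(oxan-2-yloxymethyl)benzaldehyde | CS(=O)(=O)CCOc1ccc(COC2CCCCO2)c(Br)c1C=O | intermediate (not isolated)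
6 | 2-bromo-6-hydroxy-3-(oxan-2-yloxymethyl)benzaldehyde | O=Cc1c(O)ccc(COC2CCCCO2)c1Br | intermediate
7 | 3-bromo-2-(hydroxymethyl)-4-(oxan-2-yloxymethyl)phenol | OCc1c(O)ccc(COC2CCCCO2)c1Br | intermediate
8 | {2-bromo-3-(oxan-2-yloxymethyl)-6-[tri(propan-2-yl)silyloxy]phenyl}methoxy-tri(propan-2-yl)silane | CC(C)[Si](OCc1c(O[Si](C(C)C)(C(C)C)C(C)C)ccc(COC2CCCCO2)c1Br)(C(C)C)C(C)C | intermediate
9 | {6-(oxan-2-yloxymethyl)-3-[tri(propan-2-yl)silyloxy]-2-[tri(propan-2-yl)silyloxymethyl]phenyl}lithium | [Li]c1c(COC2CCCCO2)ccc(O[Si](C(C)C)(C(C)C)C(C)C)c1CO[Si](C(C)C)(C(C)C)C(C)C | intermediate (not isolated)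
10 | 6-(oxan-2-yloxymethyl)-3-[tri(propan-2-yl)silyloxy]-2-[tri(propan-2-yl)silyloxymethyl]benzaldehyde | O=Cc1c(COC2CCCCO2)ccc(O[Si](C(C)C)(C(C)C)C(C)C)c1CO[Si](C(C)C)(C(C)C)C(C)C | intermediate
11 | prop-1-yn-1-ylmagnesium bromide | CC#C[Mg]Br | starting material
12 | bromomagnesium 1-arylbut-2-yn-1-olate from 10 and 11 (racemic) | CC#CC(O[Mg]Br)c1c(COC2CCCCO2)ccc(O[Si](C(C)C)(C(C)C)C(C)C)c1CO[Si](C(C)C)(C(C)C)C(C)C | intermediate (not isolated)
13 | methyl 1-{6-(oxan-2-yloxymethyl)-3-[tri(propan-2-yl)silyloxy]-2-[tri(propan-2-yl)silyloxymethyl]phenyl}but-2-yn-1-yl carbonate (racemic at the carbinol carbon) | CC#CC(OC(=O)OC)c1c(COC2CCCCO2)ccc(O[Si](C(C)C)(C(C)C)C(C)C)c1CO[Si](C(C)C)(C(C)C)C(C)C | intermediate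
14 | 3-methylbut-2-en-1-ol (prenol) | CC(C)=CCO | starting material
15 | [(2R)-3,3-dimethyloxiran-2-yl]methanol | CC1(C)O[C@@H]1CO | intermediate (not isolated)
16 | [(2R)-3,3-dimethyloxiran-2-yl]methyl 3-nitrobenzenesulfonate | CC1(C)O[C@@H]1COS(=O)(=O)c1cccc(c1)[N+](=O)[O-] | intermediate
17 | 1-bromo-3-fluoro-5-methylbenzene | Cc1cc(F)cc(Br)c1 | starting material
18 | (2-bromo-6-fluoro-4-methylphenyl)lithium | [Li]c1c(F)cc(C)cc1Br | intermediate (not isolated)
19 | 2-bromo-6-fluoro-4-methylbenzaldehyde | Cc1cc(F)c(C=O)c(Br)c1 | intermediate
20 | 2-bromo-4-methyl-6-[2-(methylsulfonyl)ethoxy]benzaldehyde | Cc1cc(OCCS(C)(=O)=O)c(C=O)c(Br)c1 | intermediate (not isolated)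
21 | 2-bromo-6-hydroxy-4-methylbenzaldehyde | Cc1cc(O)c(C=O)c(Br)c1 | intermediate
22 | 2-bromo-6-{[(2R)-3,3-dimethyloxiran-2-yl]methoxy}-4-methylbenzaldehyde | Cc1cc(OC[C@H]2OC2(C)C)c(C=O)c(Br)c1 | intermediate
23 | 2-bromo-6-{[(2R)-3,3-dimethyloxiran-2-yl]methoxy}-4-methylphenyl formate | Cc1cc(OC[C@H]2OC2(C)C)c(OC=O)c(Br)c1 | intermediate (not isolated)
24 | 2-bromo-6-{[(2R)-3,3-dimethyloxiran-2-yl]methoxy}-4-methylphenol (present as its potassium salt) | Cc1cc(OC[C@H]2OC2(C)C)c(O)c(Br)c1 | intermediate (not isolated)
25 | 2-[(2S)-8-bromo-6-methyl-2,3-dihydro-1,4-benzodioxin-2-yl]propan-2-ol | Cc1cc(Br)c2O[C@H](C(C)(C)O)COc2c1 | intermediate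
26 | {2-[(2S)-8-bromo-6-methyl-2,3-dihydro-1,4-benzodioxin-2-yl]propan-2-yl}oxy-trimethylsilane | Cc1cc(Br)c2O[C@H](C(C)(C)O[Si](C)(C)C)COc2c1 | intermediate
27 | {(2S)-6-methyl-2-[2-(trimethylsilyloxy)propan-2-yl]-2,3-dihydro-1,4-benzodioxin-8-yl}lithium | Cc1cc([Li])c2O[C@H](C(C)(C)O[Si](C)(C)C)COc2c1 | intermediate (not isolated)
28 | {(2S)-6-methyl-2-[2-(trimethylsilyloxy)propan-2-yl]-2,3-dihydro-1,4-benzodioxin-8-yl}zinc iodide | Cc1cc([Zn]I)c2O[C@H](C(C)(C)O[Si](C)(C)C)COc2c1 | intermediate (not isolated)
29 | (2S)-6-methyl-8-[(1R)-1-{6-(oxan-2-yloxymethyl)-3-[tri(propan-2-yl)silyloxy]-2-[tri(propan-2-yl)silyloxymethyl]phenyl}but-2-yn-1-yl]-2-[2-(trimethylsilyloxy)propan-2-yl]-2,3-dihydro-1,4-benzodioxine | CC#C[C@H](c1c(COC2CCCCO2)ccc(O[Si](C(C)C)(C(C)C)C(C)C)c1CO[Si](C(C)C)(C(C)C)C(C)C)c1cc(C)cc2c1O[C@H](C(C)(C)O[Si](C)(C)C)CO2 | intermediate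
30 | 2-[(2S)-8-{(1R)-1-[6-(hydroxymethyl)-3-[tri(propan-2-yl)silyloxy]-2-[tri(propan-2-yl)silyloxymethyl]phenyl]but-2-yn-1-yl}-6-methyl-2,3-dihydro-1,4-benzodioxin-2-yl]propan-2-ol | CC#C[C@H](c1c(CO)ccc(O[Si](C(C)C)(C(C)C)C(C)C)c1CO[Si](C(C)C)(C(C)C)C(C)C)c1cc(C)cc2c1O[C@H](C(C)(C)O)CO2 | intermediate
31 | 2-[(2S)-8-{(1R)-1-[6-(chloromethyl)-3-[tri(propan-2-yl)silyloxy]-2-[tri(propan-2-yl)silyloxymethyl]phenyl]but-2-yn-1-yl}-6-methyl-2,3-dihydro-1,4-benzodioxin-2-yl]propan-2-ol (key-step precursor) | CC#C[C@H](c1c(CCl)ccc(O[Si](C(C)C)(C(C)C)C(C)C)c1CO[Si](C(C)C)(C(C)C)C(C)C)c1cc(C)cc2c1O[C@H](C(C)(C)O)CO2 | intermediate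
32 | trimethylboroxine | CB1OB(C)OB(C)O1 | starting material
33 | 2-[(2S)-6-methyl-8-{(1R)-2-(propan-2-ylidene)-6-[tri(propan-2-yl)silyloxy]-7-[tri(propan-2-yl)silyloxymethyl]-2,3-dihydro-1H-inden-1-yl}-2,3-dihydro-1,4-benzodioxin-2-yl]propan-2-ol (key-step product) | CC(C)=C1Cc2ccc(O[Si](C(C)C)(C(C)C)C(C)C)c(CO[Si](C(C)C)(C(C)C)C(C)C)c2[C@@H]1c1cc(C)cc2c1O[C@H](C(C)(C)O)CO2 | intermediate
34 | (1R)-7-(hydroxymethyl)-1-[(2S)-2-(2-hydroxypropan-2-yl)-6-methyl-2,3-dihydro-1,4-benzodioxin-8-yl]-2-(propan-2-ylidene)-2,3-dihydro-1H-inden-6-ol | CC(C)=C1Cc2ccc(O)c(CO)c2[C@@H]1c1cc(C)cc2c1O[C@H](C(C)(C)O)CO2 | intermediate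
35 | diaporindene G, (1R)-6-hydroxy-1-[(2S)-2-(2-hydroxypropan-2-yl)-6-methyl-2,3-dihydro-1,4-benzodioxin-8-yl]-2-(propan-2-ylidene)-2,3-dihydro-1H-indene-7-carbaldehyde | CC(C)=C1Cc2ccc(O)c(C=O)c2[C@@H]1c1cc(C)cc2c1O[C@H](C(C)(C)O)CO2 | target

## Step count and least certain steps

Total step count: 19. Longest linear sequence: 13 steps (steps 1–7, then 14–19); the benzodioxane branch (steps 8–13) joins at step 14.

Step 17 (key step, proposed new method). The likely failure is methyl transfer to the benzylpalladium before it has inserted the alkyne, or ionisation and reduction of the benzylic chloride. Alkynes insert into benzyl–palladium bonds more slowly than into aryl–palladium bonds, and the alkyne here sits beside the crowded diarylmethine. The fallback uses known radical and cross-coupling chemistry and sets out from 31. Halide exchange (NaI, acetone, Finkelstein) would give the benzylic iodide F1. Iodine-atom-transfer radical cyclisation ((Bu3Sn)2 cat., light, benzene, 80 °C; 5-exo-dig attack of the benzylic radical, then iodine transfer to the alkenyl radical) would give the exocyclic alkenyl iodide F2, whose E/Z mixture is immaterial. Suzuki–Miyaura methylation of F2 with 32 (Pd(PPh3)4, K2CO3, dioxane) replaces iodine by methyl and returns to the route at 33.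

Step 14. The likely failures are coupling at the outer alkyne terminus (allene formation), slow capture of the propargylic radical and weak ligand control. Both ortho positions of the radical-bearing aryl ring are substituted, and the methyl-capped alkyne leaves its far terminus open. The fallback sets out from 10. (Trimethylsilyl)ethynylmagnesium bromide followed by ClCO2Me would give the silyl-capped propargylic carbonate F3, the best-precedented substrate class for this coupling, in which silicon blocks the far terminus. The same nickel arylation with 28 would give the silylalkyne F4. Silver-catalysed protodesilylation (AgNO3 cat., 2,6-lutidine, aqueous acetone; silyl ethers untouched) would give the terminal alkyne F5, and deprotonation of the sp C–H with n-BuLi at −78 °C followed by MeI would return to the route at 29. If induction remains poor, the C1 epimers are diastereomers and can be separated after step 15.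

Step 16. The likely failure is ionisation of the benzylic chloride para to the silyloxy group during isolation (solvolysis, quinone-methide-type loss), or activation of the tertiary alcohol. The fallback sets out from 30 and avoids a halide. ClCO2Me and pyridine at 0 °C would acylate only the primary alcohol to give the stable benzylic methyl carbonate F6. F6 would then be used directly as the electrophile in the cascade with 32 ([Pd(η3-C3H5)Cl]2, a wide-bite-angle bisphosphine, K2CO3, dioxane), since benzylic carbonates ionise to benzylpalladium species with loss of CO2 and methoxide. This comes back to the route at 33.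

Step 12. The likely failure is migration of hydride in place of the aryl group in the Criegee intermediate (benzoic acid formation), or acid-promoted opening of the trisubstituted epoxide by the carboxylic acid before ring closure. The fallback sets out from 21. Dakin oxidation (H2O2, NaOH), reliable for ortho-hydroxybenzaldehydes, would give the catechol F7 before any epoxide is present. The dianion of F7 (NaH, 2.2 equiv, DMSO) with 16 should be alkylated at the more basic, less hindered oxygen remote from bromine, and the remaining phenoxide then closes the ring as in step 12. This returns to the route at 25, with the regiochemistry to be confirmed.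

Step 19. The likely failure is oxidation of the electron-rich free phenol (phenoxyl coupling, quinone methide formation) in competition with the benzylic alcohol. The fallback sets out from 33 and oxidises before the phenol is unmasked. HF·pyridine in THF/pyridine cleaves alkyl silyl ethers faster than aryl silyl ethers and would give the benzylic alcohol F8 with the aryl TIPS ether intact. Dess–Martin oxidation (NaHCO3, CH2Cl2) would give the silyl-protected salicylaldehyde F9, and Bu4NF/AcOH would release the phenol, arriving at 35.

## Further compounds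

F1 | step 17 | 2-[(2S)-8-{(1R)-1-[6-(iodomethyl)-3-[tri(propan-2-yl)silyloxy]-2-[tri(propan-2-yl)silyloxymethyl]phenyl]but-2-yn-1-yl}-6-methyl-2,3-dihydro-1,4-benzodioxin-2-yl]propan-2-ol | CC#C[C@H](c1c(CI)ccc(O[Si](C(C)C)(C(C)C)C(C)C)c1CO[Si](C(C)C)(C(C)C)C(C)C)c1cc(C)cc2c1O[C@H](C(C)(C)O)CO2
F2 | step 17 | 2-[(2S)-8-{2-(1-iodoethylidene)-6-[tri(propan-2-yl)silyloxy]-7-[tri(propan-2-yl)silyloxymethyl]-2,3-dihydro-1H-inden-1-yl}-6-methyl-2,3-dihydro-1,4-benzodioxin-2-yl]propan-2-ol (E/Z mixture, C1 arranged as in 33) | CC(I)=C1Cc2ccc(O[Si](C(C)C)(C(C)C)C(C)C)c(CO[Si](C(C)C)(C(C)C)C(C)C)c2[C@@H]1c1cc(C)cc2c1O[C@H](C(C)(C)O)CO2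
F3 | step 14 | methyl 1-{6-(oxan-2-yloxymethyl)-3-[tri(propan-2-yl)silyloxy]-2-[tri(propan-2-yl)silyloxymethyl]phenyl}-3-(trimethylsilyl)prop-2-yn-1-yl carbonate (racemic at the carbinol carbon) | C[Si](C)(C)C#CC(OC(=O)OC)c1c(COC2CCCCO2)ccc(O[Si](C(C)C)(C(C)C)C(C)C)c1CO[Si](C(C)C)(C(C)C)C(C)C
F4 | step 14 | trimethylsilyl-capped analogue of 29 (C≡C–SiMe3 in place of C≡C–CH3, same arrangement at C1 and C2') | C[Si](C)(C)C#C[C@H](c1c(COC2CCCCO2)ccc(O[Si](C(C)C)(C(C)C)C(C)C)c1CO[Si](C(C)C)(C(C)C)C(C)C)c1cc(C)cc2c1O[C@H](C(C)(C)O[Si](C)(C)C)CO2
F5 | step 14 | terminal-alkyne analogue of 29 (C≡C–H in place of C≡C–CH3, same arrangement at C1 and C2') | C#C[C@H](c1c(COC2CCCCO2)ccc(O[Si](C(C)C)(C(C)C)C(C)C)c1CO[Si](C(C)C)(C(C)C)C(C)C)c1cc(C)cc2c1O[C@H](C(C)(C)O[Si](C)(C)C)CO2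
F6 | step 16 | benzylic methyl carbonate of 30 (CH2OCO2CH3 at C3 in place of CH2OH) | CC#C[C@H](c1c(COC(=O)OC)ccc(O[Si](C(C)C)(C(C)C)C(C)C)c1CO[Si](C(C)C)(C(C)C)C(C)C)c1cc(C)cc2c1O[C@H](C(C)(C)O)CO2
F7 | step 12 | 3-bromo-5-methylbenzene-1,2-diol | Cc1cc(O)c(O)c(Br)c1
F8 | step 19 | 2-[(2S)-8-{(1R)-7-(hydroxymethyl)-2-(propan-2-ylidene)-6-[tri(propan-2-yl)silyloxy]-2,3-dihydro-1H-inden-1-yl}-6-methyl-2,3-dihydro-1,4-benzodioxin-2-yl]propan-2-ol | CC(C)=C1Cc2ccc(O[Si](C(C)C)(C(C)C)C(C)C)c(CO)c2[C@@H]1c1cc(C)cc2c1O[C@H](C(C)(C)O)CO2
F9 | step 19 | (1R)-1-[(2S)-2-(2-hydroxypropan-2-yl)-6-methyl-2,3-dihydro-1,4-benzodioxin-8-yl]-2-(propan-2-ylidene)-6-[tri(propan-2-yl)silyloxy]-2,3-dihydro-1H-indene-7-carbaldehyde | CC(C)=C1Cc2ccc(O[Si](C(C)C)(C(C)C)C(C)C)c(C=O)c2[C@@H]1c1cc(C)cc2c1O[C@H](C(C)(C)O)CO2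
A1 | alternative 1 | silyl ether-tethered triyne, ethynyl-di(propan-2-yl)silyl ether of the 1,6-diyne carrying the benzodioxane at C1 | C#CCC(=C(C)C)[C@@H](c1cc(C)cc2c1O[C@H](C(C)(C)O)CO2)C#CCO[Si](C(C)C)(C(C)C)C#C
A2 | alternative 1 | indane-fused benzoxasilole | CC(C)=C1Cc2ccc3c(c2[C@@H]1c1cc(C)cc2c1O[C@H](C(C)(C)O)CO2)CO[Si]3(C(C)C)C(C)C
A3 | alternative 2 | racemic ortho-hydroxybenzhydrol with a 2-(trimethylsilyl)-3-methylbut-2-enyl side chain | CC(C)=C([Si](C)(C)C)Cc1ccc(O[Si](C(C)C)(C(C)C)C(C)C)c(COC(=O)C(C)(C)C)c1C(O)c1cc(C)cc(OCC=C)c1O
A4 | alternative 2 | protected 1-(3-allyloxy-2-hydroxy-5-methylphenyl)-2-isopropylideneindane | CC(C)=C1Cc2ccc(O[Si](C(C)C)(C(C)C)C(C)C)c(COC(=O)C(C)(C)C)c2[C@@H]1c1cc(C)cc(OCC=C)c1O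
A5 | alternative 3 | aryl bromide with an allylic, benzylic methyl carbonate (racemic at C1) | CC(C)=C(Cc1ccc(O[Si](C)(C)C(C)(C)C)c(CO[Si](C)(C)C(C)(C)C)c1Br)C(OC(=O)OC)c1cc(C)cc2c1O[C@H](C(C)(C)O[Si](CC)(CC)CC)CO2
A6 | alternative 3 | tris-silylated indane with the target skeleton | CC(C)=C1Cc2ccc(O[Si](C)(C)C(C)(C)C)c(CO[Si](C)(C)C(C)(C)C)c2[C@@H]1c1cc(C)cc2c1O[C@H](C(C)(C)O[Si](CC)(CC)CC)CO2
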